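**Retrosynthetic overview**

1. Quinone 17 comes from hydroquinone 16 (Ag2O), and 16 from its bis-silyl ether 15 (fluoride). The quinone is unveiled last so that no strong oxidant meets the electron-rich 2-arylfuran with its free α-position.
2. The strategy rests on the furan ring (O1, C2 bearing the quinone ring, C3–H, C4 bearing the side chain, C5–H). Its C3=C4 bond joins an unsubstituted carbon to the chain-bearing carbon, and C5 is a formyl-level carbon. C5 can therefore be an acetal carbon, C3=C4 can be made by ring-closing metathesis of mixed acetal 13 to 2-ethoxy-2,5-dihydrofuran 14, and loss of ethanol then gives furan 15 without an oxidant.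
3. Mixed acetal 13 comes from acetal exchange between the (S)-diethyl acetal ester 9 and the racemic aryl vinyl carbinol 12 (silylated 2,5-dihydroxybenzaldehyde plus a vinyl Grignard reagent).
4. Ester 9 comes from senecioylation of (S)-alcohol 7, made by CBS reduction of α-methylene ketone 6 (lithiated 2-bromoacrolein diethyl acetal plus Weinreb amide 3). This reduction sets the only stereocentre.
5. Ring order: the benzene ring is bought, the five-membered ring is closed in step 8 and aromatised in step 9, and the quinone is formed in step 11.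

Key step: step 8

Remark: the hydroquinone is carried as its bis(tert-butyldimethylsilyl) ether, and carbinol 12 is used as the racemate because its carbinol carbon becomes an sp2 furan carbon. Compounds 13 and 14 are therefore diastereomer mixtures at centres that are later lost.

**Route**

Step 1
Reactants: 1 4-methylpent-3-enoic acid
Product: 3 N-methoxy-N,4-dimethylpent-3-enamide, via acyl imidazolide 2 (not isolated)
Conditions: CDI, CH2Cl2, 0 °C to rt; then MeNH(OMe)·HCl, rt
Reagents that add atoms: N,O-dimethylhydroxylamine hydrochloride, CNOC.Cl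
Why: Weinreb amide formation through the acyl imidazolide is a neutral, base-free activation, so the β,γ-double bond should not move into conjugation.

Step 2
Reactants: 4 2-bromo-3,3-diethoxyprop-1-ene; 3 N-methoxy-N,4-dimethylpent-3-enamide
Product: 6 2-(diethoxymethyl)-6-methylhepta-1,5-dien-3-one, via vinyllithium 5 (not isolated)
Conditions: n-BuLi, THF, −78 °C; then 3, −78 °C; aq. NH4Cl
Reagents that add atoms: none
Why: Bromine–lithium exchange gives the α-(diethoxymethyl)vinyllithium, a known acrolein α-anion equivalent, and its addition to the Weinreb amide should stop at the chelated tetrahedral adduct so that only the ketone is released on quench (Weinreb ketone synthesis).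

Step 3
Reactants: 6 2-(diethoxymethyl)-6-methylhepta-1,5-dien-3-one
Product: 7 (S)-2-(diethoxymethyl)-6-methylhepta-1,5-dien-3-ol
Conditions: (R)-Me-CBS (0.2 equiv), catecholborane, toluene, −78 °C
Reagents that add atoms: none
Why: Corey–Bakshi–Shibata reduction, in which the ketone should bind the oxazaborolidine boron anti to the α-branched alkenyl group (the large substituent against the CH2 of the prenyl arm), so that the (R)-catalyst delivers hydride to the Re face and sets the (S)-carbinol, while catecholborane at −78 °C should leave the alkenes and the acetal alone.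

Step 4
Reactants: 7 (S)-2-(diethoxymethyl)-6-methylhepta-1,5-dien-3-ol; 8 3-methylbut-2-enoyl chloride
Product: 9 (S)-2-(diethoxymethyl)-6-methylhepta-1,5-dien-3-yl 3-methylbut-2-enoate
Conditions: pyridine, CH2Cl2, 0 °C to rt
Reagents that add atoms: none
Why: O-acylation of a secondary alcohol by an acid chloride through the acylpyridinium ion, with pyridine rather than a trialkylamine as base so that the acid chloride is not dehydrohalogenated to a vinylketene that would move the double bond, and with the carbinol C–O bond untouched so that the (S)-centre is kept.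

Step 5
Reactants: 10 2,5-dihydroxybenzaldehyde
Product: 11 2,5-bis(tert-butyldimethylsilyloxy)benzaldehyde
Conditions: TBSCl, imidazole, DMF, rt
Reagents that add atoms: tert-butyldimethylsilyl chloride, CC(C)(C)[Si](C)(C)Cl
Why: Standard imidazole-promoted silylation of both phenols gives ethers that should survive Grignard addition, weak acid and metathesis and can later be removed by fluoride.

Step 6
Reactants: 11 2,5-bis(tert-butyldimethylsilyloxy)benzaldehyde
Product: 12 rac-1-[2,5-bis(tert-butyldimethylsilyloxy)phenyl]prop-2-en-1-ol
Conditions: CH2=CHMgBr, THF, −78 °C; aq. NH4Cl at −78 °C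
Reagents that add atoms: vinylmagnesium bromide, C=C[Mg]Br
Why: Grignard 1,2-addition to the aldehyde, with the new carbinol centre formed as the racemate on purpose because it becomes an sp2 carbon in step 9, and with a cold quench to keep the ortho silyl group from migrating to the alkoxide.

Step 7
Reactants: 9 (S)-2-(diethoxymethyl)-6-methylhepta-1,5-dien-3-yl 3-methylbut-2-enoate; 12 rac-1-[2,5-bis(tert-butyldimethylsilyloxy)phenyl]prop-2-en-1-ol
Product: 13 (3S)-2-{[1-(2,5-bis(tert-butyldimethylsilyloxy)phenyl)prop-2-en-1-yloxy](ethoxy)methyl}-6-methylhepta-1,5-dien-3-yl 3-methylbut-2-enoate (diastereomer mixture at the acetal and benzylic carbons)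
Conditions: PPTS (10 mol %), toluene, 5 Å MS, 50 °C
Reagents that add atoms: none
Why: Brønsted-acid-catalysed transacetalisation, in which PPTS ionises the diethyl acetal to an oxocarbenium ion that the allylic alcohol captures while the sieves take up ethanol; the bulk of the secondary benzylic alkoxy group should disfavour a second exchange, and PPTS is too weak to ionise the allylic ester or cleave aryl silyl ethers.

Step 8
Reactants: 13 mixed acetal (3S)-2-{[1-(2,5-bis(tert-butyldimethylsilyloxy)phenyl)prop-2-en-1-yloxy](ethoxy)methyl}-6-methylhepta-1,5-dien-3-yl 3-methylbut-2-enoate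
Product: 14 (1S)-1-[5-(2,5-bis(tert-butyldimethylsilyloxy)phenyl)-2-ethoxy-2,5-dihydrofuran-3-yl]-4-methylpent-3-en-1-yl 3-methylbut-2-enoate (diastereomer mixture at ring C2 and C5)
Conditions: second-generation Grubbs catalyst RuCl2(=CHPh)(PCy3)(H2IMes) (5 mol %), CH2Cl2 (0.01 M), 40 °C, Ar sparge
Reagents that add atoms: none
Why: The ruthenium benzylidene should exchange onto the monosubstituted vinyl group of 13, the new alkylidene should add to the neighbouring 1,1-disubstituted alkene in an intramolecular [2+2] step, and cycloreversion of the ruthenacyclobutane should form the ring C=C bond and a ruthenium methylidene that carries the chain with loss of ethylene. The closest known reaction type is the ring-closing metathesis of mixed allyl acetals of acroleins to 2-alkoxy-2,5-dihydrofurans. The single ring formed, the 2,5-dihydrofuran, closes by alkene–alkene metathesis of two alkene carbons that are linked by the C–O–C acetal bridge, which makes the ring five-membered. No stereocentre is created: the acetal and benzylic centres are carried as mixtures and vanish in step 9, and the (S)-carbinol is a spectator under the neutral conditions. The step needs chemoselectivity for the two terminal alkenes over the trisubstituted prenyl and senecioyl alkenes; this should be secured by the poor loading of the catalyst on trisubstituted and conjugated alkenes, by five-membered closure being much faster than the eight-membered alternative through the prenyl group, and by high dilution with purging of ethylene to suppress cross-metathesis.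

Step 9
Reactants: 14 (1S)-1-[5-(2,5-bis(tert-butyldimethylsilyloxy)phenyl)-2-ethoxy-2,5-dihydrofuran-3-yl]-4-methylpent-3-en-1-yl 3-methylbut-2-enoate
Product: 15 (S)-1-[5-(2,5-bis(tert-butyldimethylsilyloxy)phenyl)furan-3-yl]-4-methylpent-3-en-1-yl 3-methylbut-2-enoate
Conditions: PPTS (20 mol %), CH2Cl2, rt
Reagents that add atoms: none
Why: Acid-catalysed aromatising 1,4-elimination, in which loss of ethanol from the cyclic acetal gives a conjugated oxocarbenium ion that sheds the benzylic ring proton, so both ring stereocentres vanish and the furan forms without an oxidant, while the side-chain ester should not ionise under PPTS and the (S)-centre is kept.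

Step 10
Reactants: 15 (S)-1-[5-(2,5-bis(tert-butyldimethylsilyloxy)phenyl)furan-3-yl]-4-methylpent-3-en-1-yl 3-methylbut-2-enoate
Product: 16 (S)-1-[5-(2,5-dihydroxyphenyl)furan-3-yl]-4-methylpent-3-en-1-yl 3-methylbut-2-enoate
Conditions: TBAF, AcOH, THF, 0 °C, under Ar
Reagents that add atoms: none
Why: Fluoride-mediated cleavage of aryl silyl ethers, buffered with acetic acid so that the senecioate should not be attacked and the phenoxide should not be air-oxidised in an uncontrolled way.

Step 11
Reactants: 16 (S)-1-[5-(2,5-dihydroxyphenyl)furan-3-yl]-4-methylpent-3-en-1-yl 3-methylbut-2-enoate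
Product: 17 (S)-1-[5-(3,6-dioxocyclohexa-1,4-dien-1-yl)furan-3-yl]-4-methylpent-3-en-1-yl 3-methylbut-2-enoate
Conditions: Ag2O, MgSO4, Et2O, rt, dark
Reagents that add atoms: none
Why: Two-electron oxidation of a hydroquinone to the p-benzoquinone by Ag2O, an oxidant too mild to attack the furan, the prenyl alkene or the esters.

**Compound list**

1 | 4-methylpent-3-enoic acid | CC(C)=CCC(=O)O | starting material
2 | 1-(4-methylpent-3-enoyl)-1H-imidazole | CC(C)=CCC(=O)n1ccnc1 | intermediate
3 | N-methoxy-N,4-dimethylpent-3-enamide | CC(C)=CCC(=O)N(C)OC | intermediate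
4 | 2-bromo-3,3-diethoxyprop-1-ene | C=C(Br)C(OCC)OCC | starting material
5 | (3,3-diethoxyprop-1-en-2-yl)lithium | [Li]C(=C)C(OCC)OCC | intermediate
6 | 2-(diethoxymethyl)-6-methylhepta-1,5-dien-3-one | CCOC(OCC)C(=C)C(=O)CC=C(C)C | intermediate
7 | (S)-2-(diethoxymethyl)-6-methylhepta-1,5-dien-3-ol | CCOC(OCC)C(=C)[C@@H](O)CC=C(C)C | intermediate
8 | 3-methylbut-2-enoyl chloride | CC(C)=CC(=O)Cl | starting material
9 | (S)-2-(diethoxymethyl)-6-methylhepta-1,5-dien-3-yl 3-methylbut-2-enoate | CCOC(OCC)C(=C)[C@@H](OC(=O)C=C(C)C)CC=C(C)C | intermediate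
10 | 2,5-dihydroxybenzaldehyde | O=Cc1cc(O)ccc1O | starting material
11 | 2,5-bis(tert-butyldimethylsilyloxy)benzaldehyde | O=Cc1cc(O[Si](C)(C)C(C)(C)C)ccc1O[Si](C)(C)C(C)(C)C | intermediate
12 | rac-1-[2,5-bis(tert-butyldimethylsilyloxy)phenyl]prop-2-en-1-ol | C=CC(O)c1cc(O[Si](C)(C)C(C)(C)C)ccc1O[Si](C)(C)C(C)(C)C | intermediate
13 | (3S)-2-{[1-(2,5-bis(tert-butyldimethylsilyloxy)phenyl)prop-2-en-1-yloxy](ethoxy)methyl}-6-methylhepta-1,5-dien-3-yl 3-methylbut-2-enoate, diastereomer mixture at the acetal and benzylic carbons | C=CC(c1cc(O[Si](C)(C)C(C)(C)C)ccc1O[Si](C)(C)C(C)(C)C)OC(OCC)C(=C)[C@@H](OC(=O)C=C(C)C)CC=C(C)C | intermediate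
14 | (1S)-1-[5-(2,5-bis(tert-butyldimethylsilyloxy)phenyl)-2-ethoxy-2,5-dihydrofuran-3-yl]-4-methylpent-3-en-1-yl 3-methylbut-2-enoate, diastereomer mixture at ring C2 and C5 | CCOC1OC(c2cc(O[Si](C)(C)C(C)(C)C)ccc2O[Si](C)(C)C(C)(C)C)C=C1[C@@H](OC(=O)C=C(C)C)CC=C(C)C | intermediate
15 | (S)-1-[5-(2,5-bis(tert-butyldimethylsilyloxy)phenyl)furan-3-yl]-4-methylpent-3-en-1-yl 3-methylbut-2-enoate | CC(C)=CC[C@H](OC(=O)C=C(C)C)c1coc(-c2cc(O[Si](C)(C)C(C)(C)C)ccc2O[Si](C)(C)C(C)(C)C)c1 | intermediate
16 | (S)-1-[5-(2,5-dihydroxyphenyl)furan-3-yl]-4-methylpent-3-en-1-yl 3-methylbut-2-enoate | CC(C)=CC[C@H](OC(=O)C=C(C)C)c1coc(-c2cc(O)ccc2O)c1 | intermediate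
17 | (S)-1-[5-(3,6-dioxocyclohexa-1,4-dien-1-yl)furan-3-yl]-4-methylpent-3-en-1-yl 3-methylbut-2-enoate | CC(C)=CC[C@H](OC(=O)C=C(C)C)c1coc(C2=CC(=O)C=CC2=O)c1 | target

**Step count**

Total: 11 steps. Longest linear sequence: 9 steps (steps 1–4 and 7–11); the two-step aryl branch (steps 5 and 6) joins at step 7.

**Steps most likely to fail**

Step 7 (acetal exchange). Under equilibrium control the exchange may stall or run on to the doubly exchanged acetal, and the acid may ionise the benzylic allylic alcohol so that it transposes or etherifies. The fallback sets out from 9 and replaces the equilibrium by a stoichiometric, base-buffered activation of a single ethoxy group. Treatment of 9 with TESOTf and 2,4,6-collidine in CH2Cl2 at 0 °C should give 1-[(ethoxy){(3S)-6-methyl-3-[(3-methylbut-2-enoyl)oxy]hepta-1,5-dien-2-yl}methyl]-2,4,6-trimethylpyridinium triflate F1, which is not isolated. Addition of carbinol 12 should displace collidine and give the mixed acetal, so the route is rejoined at 13.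

Step 8 (ring-closing metathesis). The ruthenium alkylidene may fail to engage the congested 1,1-disubstituted alkene, which is flanked by the acetal carbon and the acyloxy-bearing carbon, so that cross-metathesis at the vinyl group outruns ring closure. The fallback sets out from Weinreb amide 3 and builds the aryl–furan bond by cross-coupling instead. 3-Bromofuran with n-BuLi in THF at −78 °C should give furan-3-yllithium F2, which is acylated by 3 to 1-(furan-3-yl)-4-methylpent-3-en-1-one F3. Reduction with (R)-Me-CBS and catecholborane in toluene at −78 °C should give (S)-1-(furan-3-yl)-4-methylpent-3-en-1-ol F4, with the furyl group as the large substituent. Acylation with 8 in pyridine should give (S)-1-(furan-3-yl)-4-methylpent-3-en-1-yl 3-methylbut-2-enoate F5. Iridium-catalysed C–H borylation ([Ir(OMe)(cod)]2, 4,4'-di-tert-butyl-2,2'-bipyridine, B2pin2, THF, rt) should take place at the unhindered α-position remote from the side chain and give (S)-4-methyl-1-[5-(4,4,5,5-tetramethyl-1,3,2-dioxaborolan-2-yl)furan-3-yl]pent-3-en-1-yl 3-methylbut-2-enoate F6. Suzuki–Miyaura coupling (Pd(OAc)2, SPhos, K3PO4, THF–H2O, 40 °C) with 2-bromo-1,4-bis(tert-butyldimethylsilyloxy)benzene F7, made from bromohydroquinone with TBSCl and imidazole, should then give the furan, so the route is rejoined at 15.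

Step 2 (ketone formation). The vinyllithium may deprotonate the doubly activated α-CH2 of the Weinreb amide instead of adding to it, which would return the amide on quench. The fallback sets out from 3 and uses a more electrophilic acceptor. Reduction of 3 with i-Bu2AlH in THF at −78 °C should give 4-methylpent-3-enal F8, which is used at once as a cold solution. Addition of vinyllithium 5 (from 4 and n-BuLi) at −78 °C should give racemic 2-(diethoxymethyl)-6-methylhepta-1,5-dien-3-ol F9. Oxidation with Dess–Martin periodinane and NaHCO3 in CH2Cl2 should give the ketone, so the route is rejoined at 6.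

**Further compounds**

F1 | step 7 | 1-[(ethoxy){(3S)-6-methyl-3-[(3-methylbut-2-enoyl)oxy]hepta-1,5-dien-2-yl}methyl]-2,4,6-trimethylpyridinium triflate | C=C(C(OCC)[n+]1c(C)cc(C)cc1C)[C@@H](OC(=O)C=C(C)C)CC=C(C)C.[O-]S(=O)(=O)C(F)(F)F
F2 | step 8 | furan-3-yllithium | [Li]c1ccoc1
F3 | step 8 | 1-(furan-3-yl)-4-methylpent-3-en-1-one | CC(C)=CCC(=O)c1ccoc1
F4 | step 8 | (S)-1-(furan-3-yl)-4-methylpent-3-en-1-ol | CC(C)=CC[C@H](O)c1ccoc1
F5 | step 8 | (S)-1-(furan-3-yl)-4-methylpent-3-en-1-yl 3-methylbut-2-enoate | CC(C)=CC[C@H](OC(=O)C=C(C)C)c1ccoc1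
F6 | step 8 | (S)-4-methyl-1-[5-(4,4,5,5-tetramethyl-1,3,2-dioxaborolan-2-yl)furan-3-yl]pent-3-en-1-yl 3-methylbut-2-enoate | CC(C)=CC[C@H](OC(=O)C=C(C)C)c1coc(B2OC(C)(C)C(C)(C)O2)c1
F7 | step 8 | 2-bromo-1,4-bis(tert-butyldimethylsilyloxy)benzene | CC(C)(C)[Si](C)(C)Oc1ccc(O[Si](C)(C)C(C)(C)C)c(Br)c1
F8 | step 2 | 4-methylpent-3-enal | CC(C)=CCC=O
F9 | step 2 | rac-2-(diethoxymethyl)-6-methylhepta-1,5-dien-3-ol | CCOC(OCC)C(=C)C(O)CC=C(C)C
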